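Follow the rate.

| flask | starting material | coupling partner | free catalyst | remark | time |
|---|---|---|---|---|---|
| epsilon | 0.034 M | 0.95 equiv | 15 mol% | run made earlier |  |
| alpha | 0.075 M | 0.95 equiv | 15 mol% | run made earlier |  |
| flask | 0.050 M | 0.950 equiv | 15 mol% |  | 30 h |

- epsilon (time / h: starting material / %, target / %): 8.00: 59.0, 35.4; 15.0: 37.4, 57.3; 25.0: 19.2, 74.6; 30.0: 14.4, 78.9
- alpha (time / h: starting material / %, target / %): 8.00: 38.0, 55.1; 15.0: 15.8, 77.5; 25.0: 6.0, 85.4; 30.0: 3.6, 85.8

(scatter of a reading: 0.3 percentage points)

- part of the starting material that has reacted at 30 h
- share of the unused coupling partner that is free and not bound as idle adduct, at 30 h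

- the earlier runs do not show how much of coupling partner is bound; that part of a forecast is a guess

Starting material, A, leaves at a rate r = k̄A, where k̄, an apparent pseudo-first-order constant, is the share of remaining A lost per hour, averaged over the time t. Integrating gives a closed form:

left = charged × exp(−k̄t), so k̄ = ln(charged/left)/t

At 30.0 h, epsilon gives 0.0646 /h and alpha 0.111 /h. The constant grows less than in proportion to concentration: the readings give an order n of 0.682. Carried to the flask's charge:

k̄(flask) = k̄(epsilon) × (0.050 M/0.034 M)^n = 0.0840 /h

This mean loss constant carries two slowings. On this reckoning, the loss of starting material cuts the flask's rate by a factor of 12.4 over 30 h. The constant itself sags in the alpha readings: they give 0.121 /h over the first 8.00 h and 0.0986 /h from 15.0 h to 30.0 h, a factor of 1.23, and the mean read from the runs already contains such sagging. Accumulated in the flask: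

unreacted share = exp(−k̄t) = 8.05 %, so c = 92.0 %

The forecast stands at 92 % for c and 50 % for fr: “The free share is a guess”.

The flask gives 92.3 % and 76.8 %: c agrees, and fr lies 27 percentage points above the guess.

    starting material + free catalyst → catalyst intermediate A (k = 20.0 /M/h)
    coupling partner + catalyst intermediate A → catalyst intermediate B (k = 79.0 /M/h)
    catalyst intermediate B → released group + catalyst intermediate C (k = 7.10 /h)
    catalyst intermediate C → free catalyst + target (k = 2.10 /h)
    coupling partner + released group ⇌ idle adduct, settled at all times (K = 6.90 /M)
    starting material → decomposition product (k = 6.40 × 10⁻⁵ /h)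
    free catalyst + target → spent catalyst (k = 0.610 /M/h)

The flask's own k̄ at 30 h comes to 0.0854 /h, and the flask has not come to rest: 7.71 % of the starting material charged remains, and 4.72 % of the coupling partner's own charge remains unbound. Ten times the time lifts c to 99.3 %, a gain of 7 points. Between 30 h and 300 h, k̄ for starting material averages 0.00895 /h. By 300 h, free catalyst stands at 0.00737 % and spent catalyst at 71.8 % of the catalyst charged, while target stands at 84.2 % of the starting material charged, against 84.3 % at 30.0 h.

The runs come from a simulation for an exercise, noise included.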